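I began by asking which amounts in this flask change slowly enough to be frozen.

starting material 0.050 M; gas phase 1.6 mM (held); protic impurity 0.0150 M; catalyst 2 mol%; time 3.0 h

    gas phase ⇌ dissolved gas, rate k1*(csat - [dissolved gas]) (k1 = 0.248 min⁻¹, csat = 1.6 mM)
    starting material + dissolved gas + catalyst → catalyst + target (k2 = 2640 M⁻² min⁻¹)
    starting material + protic impurity → quenched substrate (k3 = 11.5 M⁻¹ min⁻¹)
    starting material + target → side product (k4 = 0.607 M⁻¹ min⁻¹)

- a species is counted by the starting material in it: one side product counts as two
- at the start none of the gas is dissolved
- run time (flask): 3.0 h

* the target standing at 3.0 h, as a percentage of the starting material charged
* the change that raises the amount of target at 3.0 h, in percent of the starting material charged most ("none" if none brings more than 2 percentage points) (summer / dusk / midnight / none)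
* amount of target at 3.0 h, in percent of the starting material charged, after dusk

- summer: doubling the saturation concentration of gas phase, all else as stated
- dusk: doubling the amount of catalyst, all else as stated
- midnight: doubling the transfer coefficient of step 1, all else as stated

Gas transfer refills the solution in about 4.03 min, much shorter than the run, so I froze the dissolved gas where supply balances consumption, a quasi-steady state. The protic impurity removes 0.0150 M of starting material early, and I froze the starting material at 17.5 mM, half of what remains, as a mid-run guess. With the catalyst at 1.00 mM, the gas then stands at 84.3% of saturation.

Starting material multiplies both the making of target and its loss to side product, so it cancels from their balance. That balance lies at 11.7% of the charge; I call this the target ceiling, the level at which target is made as fast as it is consumed. The gap to it shrinks exponentially with the side-reaction constant times starting material times time, so the target covers 85.2% of the way, and I committed to 10.0%.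

Summer doubles the ceiling at the same gas share. Dusk doubles it too, but lowers the share to 72.9%, giving 17.3%. Midnight, which doubles the transfer coefficient of step 1, merely lifts the share to 91.5%. My choice was summer.

The forecast gave 10.4% (from 9.4% to 11.4%), summer as best and 17.3% after dusk (from 15.8% to 18.8%), holding that “Gas supply is limiting”.

The simulation gave 10.5%, summer as best and 17.5% after dusk. This flask thus stood at 89.7% of my ceiling. Its dissolved gas read 80.1% of saturation at 1.50 h, lower than my frozen share, with 45.8% of the charge then standing as starting material. For the neighbouring flask with 3.4 mol% of catalyst, the same reckoning puts the ceiling at 18.0% and the target at 15.3%; that flask held 15.7%.

All constants come from no measurement; what happens was integrated by code.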